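Everything rests on opening ring C of the top epicatechin gallate unit across C2–C3 and C4–C4a. C2 lies between O1 of phloroglucinol ring A and catechol ring B, so it can be an aryl oxocarbenium carbon; C4 is benzylic to C8 of the middle unit, so C3=C4 can be an (E)-enol gallate styrene on a benzylated epicatechin gallate-(4β→8)-catechin dimer. A chiral-acid-mediated oxa-Povarov annulation of these partners should close ring C, carry in the C3 gallate and set C2, C3 and C4 in one operation. The dimer comes from (−)-epicatechin and (+)-catechin by flavan-4-yl cation coupling; hydrogenolysis ends the route.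

Key step: step 12

Assumption: compounds 5, 11, 15 and 16 are taken as commercial; the antipode of the chiral acid in step 12 would be fixed by trying both.

Step 1
Reactants: 1 (−)-epicatechin
Product: 2 5,7,3',4'-tetra-O-benzyl-(−)-epicatechin
Conditions: BnBr, K2CO3, DMF, 0 °C to rt
Reagents that add atoms: benzyl bromide, BrCc1ccccc1
Why: Williamson ether synthesis in which the four phenols are alkylated selectively over the secondary 3-OH under carbonate conditions, with no stereocentre touched.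

Step 2
Reactants: 2 5,7,3',4'-tetra-O-benzyl-(−)-epicatechin
Product: 3 (2R,3R,4S)-5,7,3',4'-tetra-O-benzyl-4-(2-ethoxyethoxy)flavan-3-ol
Conditions: DDQ, 2-ethoxyethanol, CH2Cl2, rt
Reagents that add atoms: 2-ethoxyethanol, CCOCCO
Why: DDQ benzylic oxidation (hydride abstraction at C4, activated by ring A) with capture of the cation by the alcohol anti to the 3-OH, giving the 4β ether whose C4 centre is erased again on ionisation in step 7.

Step 3
Reactants: 3 (2R,3R,4S)-5,7,3',4'-tetra-O-benzyl-4-(2-ethoxyethoxy)flavan-3-ol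
Product: 4 (2R,3R,4S)-8-bromo-5,7,3',4'-tetra-O-benzyl-4-(2-ethoxyethoxy)flavan-3-ol
Conditions: NBS, CH2Cl2, −78 °C to rt
Reagents that add atoms: N-bromosuccinimide, O=C1CCC(=O)N1Br
Why: electrophilic aromatic bromination at C8, the more reactive free position of ring A, which caps C8 against self-condensation in step 7 and provides the handle for step 8.

Step 4
Reactants: 4 (2R,3R,4S)-8-bromo-5,7,3',4'-tetra-O-benzyl-4-(2-ethoxyethoxy)flavan-3-ol; 5 3,4,5-tris(benzyloxy)benzoic acid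
Product: 6 8-bromo-5,7,3',4'-tetra-O-benzyl-4β-(2-ethoxyethoxy)epicatechin 3-O-[3,4,5-tris(benzyloxy)benzoate]
Conditions: DCC, DMAP, CH2Cl2, rt
Reagents that add atoms: none
Why: Steglich esterification of the axial 3-OH through the acylpyridinium, with retention at C3.

Step 5
Reactants: 7 (+)-catechin
Product: 8 5,7,3',4'-tetra-O-benzyl-(+)-catechin
Conditions: BnBr, K2CO3, DMF, 0 °C to rt
Reagents that add atoms: benzyl bromide, BrCc1ccccc1
Why: Williamson ether synthesis selective for the phenols, as in step 1.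

Step 6
Reactants: 8 5,7,3',4'-tetra-O-benzyl-(+)-catechin
Product: 9 3,5,7,3',4'-penta-O-benzyl-(+)-catechin
Conditions: NaH, BnBr, DMF, 0 °C to rt
Reagents that add atoms: benzyl bromide, BrCc1ccccc1
Why: Williamson etherification of the alkoxide, capping the 3-OH so that it cannot trap the oxocarbenium ion of step 12 in an oxa-Pictet–Spengler closure onto ring B; no stereocentre is touched.

Step 7
Reactants: 6 8-bromo-5,7,3',4'-tetra-O-benzyl-4β-(2-ethoxyethoxy)epicatechin 3-O-[3,4,5-tris(benzyloxy)benzoate]; 9 3,5,7,3',4'-penta-O-benzyl-(+)-catechin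
Product: 10 bromo dimer: 8-bromo-5,7,3',4'-tetra-O-benzyl-3-O-[3,4,5-tris(benzyloxy)benzoyl]epicatechin-(4β→8)-3,5,7,3',4'-penta-O-benzylcatechin
Conditions: TMSOTf (0.2 equiv), CH2Cl2, −78 °C, 9 in excess (3 equiv)
Reagents that add atoms: none
Why: Lewis-acid-mediated flavan-4-yl cation Friedel–Crafts coupling in which C8 of the catechin nucleophile attacks the C4 cation anti to the axial 3-O-galloyl group (α face shielded, acyloxonium participation), setting C4 of the middle unit as 4β (3,4-trans).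

Step 8
Reactants: 10 bromo dimer; 11 (E)-1,2-bis(4,4,5,5-tetramethyl-1,3,2-dioxaborolan-2-yl)ethene
Product: 12 (E)-alkenyl pinacol boronate dimer: 8-[(E)-2-(4,4,5,5-tetramethyl-1,3,2-dioxaborolan-2-yl)vinyl]-5,7,3',4'-tetra-O-benzyl-3-O-[3,4,5-tris(benzyloxy)benzoyl]epicatechin-(4β→8)-3,5,7,3',4'-penta-O-benzylcatechin
Conditions: Pd(OAc)2 (5 mol%), SPhos (10 mol%), K3PO4, toluene/H2O, 80 °C, 11 in excess (3 equiv)
Reagents that add atoms: none
Why: Suzuki–Miyaura mono-coupling of the di-ortho-alkoxy aryl bromide with one boron terminus of the bis(boryl)ethene, with retention of the (E)-geometry.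

Step 9
Reactants: 12 (E)-alkenyl pinacol boronate dimer
Product: 13 potassium (E)-alkenyltrifluoroborate dimer: the same dimer carrying (E)-CH=CH–BF3K at C8 of the upper unit
Conditions: KHF2, MeOH/THF/H2O, rt
Reagents that add atoms: potassium hydrogen difluoride, F.[F-].[K+]
Why: standard exchange of a pinacol boronate into the trifluoroborate salt, the boron form suited to copper-mediated C–O coupling, with the alkene geometry untouched.

Step 10
Reactants: 13 potassium (E)-alkenyltrifluoroborate dimer; 5 3,4,5-tris(benzyloxy)benzoic acid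
Product: 14 (E)-enol gallate dimer: 8-[(E)-2-[3,4,5-tris(benzyloxy)benzoyloxy]vinyl]-5,7,3',4'-tetra-O-benzyl-3-O-[3,4,5-tris(benzyloxy)benzoyl]epicatechin-(4β→8)-3,5,7,3',4'-penta-O-benzylcatechin
Conditions: CuBr (10 mol%), DMAP (20 mol%), 4 Å MS, O2 (1 atm), CH2Cl2/MeCN, 40 °C
Reagents that add atoms: none
Why: Chan–Lam-type copper-catalysed oxidative coupling of an alkenyltrifluoroborate with a carboxylic acid, which should deliver the enol ester with retention of the (E)-geometry, the acetate-free copper source excluding a competing enol acetate.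

Step 11
Reactants: 15 3,4-bis(benzyloxy)benzaldehyde; 16 3,5-bis(benzyloxy)phenol
Product: 18 racemic [3,5-bis(benzyloxy)phenoxy][3,4-bis(benzyloxy)phenyl]methyl pivalate, via α-chloro pivalate 17 (not isolated)
Conditions: PivCl, ZnCl2 (2 mol%), CH2Cl2, 0 °C to rt; then 16, Cs2CO3, MeCN, 0 °C
Reagents that add atoms: pivaloyl chloride, CC(C)(C)C(Cl)=O
Why: ZnCl2-catalysed addition of the acyl chloride to the aldehyde gives the α-chloroalkyl ester, whose chloride is displaced at oxygen by the caesium phenoxide (Williamson-type, ionisation-assisted); the new acetal centre is racemic and is erased on ionisation in step 12.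

Step 12
Reactants: 14 (E)-enol gallate dimer; 18 racemic [3,5-bis(benzyloxy)phenoxy][3,4-bis(benzyloxy)phenyl]methyl pivalate
Product: 21 nonadeca-O-benzyl trimer, via aryl oxocarbenium ion 19 (not isolated), via benzylic cation 20 (not isolated)
Conditions: 3,3'-bis(2,4,6-triisopropylphenyl)-1,1'-binaphthyl-2,2'-diyl N-triflylphosphoramide (10 mol%; the antipode that gives 2R,3R,4R in the top unit), 4 Å MS, CH2Cl2, −60 °C, slow addition of 18 (1.5 equiv)
Reagents that add atoms: none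
Why: Proposed new method: the chiral acid ionises the acetal with loss of pivalic acid to the (E)-aryl oxocarbenium ion, a cationic 2-oxadiene (C4a=C8a–O1+=C2), whose C2 is attacked by C3 of the (E)-enol gallate (Prins-type addition) to give a cation at C4, stabilised by the 5,7-bis(benzyloxy) ring A of the middle unit, and C4 is then captured by the ortho carbon C4a of the 3,5-bis(benzyloxy)phenoxy ring with loss of a proton that returns the acid; the closest known reaction type is the SnCl4-promoted oxa-Povarov reaction of aryl oxocarbenium ions with styrenes, while chiral-anion control of oxocarbenium ions is known from oxa-Pictet–Spengler reactions and chromene acetal substitutions, and neither has been shown with a β-acyloxystyrene. Ring C of the top unit closes as a formal inverse-electron-demand [4+2] cycloaddition, in stepwise terms a 6-exo-trig Friedel–Crafts alkylation at C4. The regiochemistry needed (C3 to C2, C4 to C4a) is secured because the trialkoxyaryl group at C4 stabilises a cation far better than the acyloxy group at C3 and because pivalate, not aryloxide, is the leaving group of the acetal. C3/C4 trans follows from the (E)-alkene in an asynchronous addition and, if the C4 cation lives long enough to rotate, from closure anti to the C3 galloyloxy group with the C4 aryl pseudo-axial, away from the peri 5-benzyloxy group, as in 4β-selective captures of 2,3-cis flavan-4-yl cations; C2/C3 cis needs the endo placement of the galloyloxy group (carbonyl oxygen over the cationic oxadiene) with the bulky C4 aryl exo. The absolute sense (2R,3R,4R) cannot be relayed reliably from the remote centres of the dimer and is assigned to the chiral phosphoramide anion paired with the oxocarbenium ion, the matched antipode being selected. Slow addition of the acetal keeps the oxocarbenium ion dilute so that the alkene should outcompete the hindered C6–H positions of the dimer and the phloroglucinol ring of the acetal itself.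

Step 13
Reactants: 21 nonadeca-O-benzyl trimer
Product: 22 epicatechin-3-O-gallate-(4β→8)-epicatechin-3-O-gallate-(4β→8)-catechin
Conditions: H2 (1 atm), Pd(OH)2/C, THF/MeOH/H2O, rt
Reagents that add atoms: none
Why: global hydrogenolysis of the nineteen benzyl ethers under neutral conditions, which should leave the gallate esters, the interflavan bonds and all stereocentres untouched.

Compound list

1 | (−)-epicatechin: (2R,3R)-2-(3,4-dihydroxyphenyl)chromane-3,5,7-triol | O[C@@H]1Cc2c(O)cc(O)cc2O[C@@H]1c1ccc(O)c(O)c1 | starting material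
2 | 5,7,3',4'-tetra-O-benzyl-(−)-epicatechin (2R,3R) | O[C@@H]1Cc2c(OCc9ccccc9)cc(OCc9ccccc9)cc2O[C@@H]1c1ccc(OCc9ccccc9)c(OCc9ccccc9)c1 | intermediate
3 | (2R,3R,4S)-5,7,3',4'-tetra-O-benzyl-4-(2-ethoxyethoxy)flavan-3-ol (4β ether, trans to the 3-OH) | O[C@@H]1[C@@H](OCCOCC)c2c(OCc9ccccc9)cc(OCc9ccccc9)cc2O[C@@H]1c1ccc(OCc9ccccc9)c(OCc9ccccc9)c1 | intermediate
4 | (2R,3R,4S)-8-bromo-5,7,3',4'-tetra-O-benzyl-4-(2-ethoxyethoxy)flavan-3-ol | O[C@@H]1[C@@H](OCCOCC)c2c(OCc9ccccc9)cc(OCc9ccccc9)c(Br)c2O[C@@H]1c1ccc(OCc9ccccc9)c(OCc9ccccc9)c1 | intermediate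
5 | 3,4,5-tris(benzyloxy)benzoic acid | OC(=O)c1cc(OCc9ccccc9)c(OCc9ccccc9)c(OCc9ccccc9)c1 | starting material
6 | 8-bromo-5,7,3',4'-tetra-O-benzyl-4β-(2-ethoxyethoxy)epicatechin 3-O-[3,4,5-tris(benzyloxy)benzoate] | O=C(O[C@@H]1[C@@H](OCCOCC)c2c(OCc9ccccc9)cc(OCc9ccccc9)c(Br)c2O[C@@H]1c1ccc(OCc9ccccc9)c(OCc9ccccc9)c1)c1cc(OCc9ccccc9)c(OCc9ccccc9)c(OCc9ccccc9)c1 | intermediate
7 | (+)-catechin: (2R,3S)-2-(3,4-dihydroxyphenyl)chromane-3,5,7-triol | Oc1cc(O)c2c(c1)O[C@H](c1ccc(O)c(O)c1)[C@@H](O)C2 | starting material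
8 | 5,7,3',4'-tetra-O-benzyl-(+)-catechin (2R,3S) | O(Cc9ccccc9)c1cc(OCc9ccccc9)c2c(c1)O[C@H](c1ccc(OCc9ccccc9)c(OCc9ccccc9)c1)[C@@H](O)C2 | intermediate
9 | 3,5,7,3',4'-penta-O-benzyl-(+)-catechin (2R,3S) | O(Cc9ccccc9)c1cc(OCc9ccccc9)c2c(c1)O[C@H](c1ccc(OCc9ccccc9)c(OCc9ccccc9)c1)[C@@H](OCc9ccccc9)C2 | intermediate
10 | bromo dimer: 8-bromo-5,7,3',4'-tetra-O-benzyl-3-O-[3,4,5-tris(benzyloxy)benzoyl]epicatechin-(4β→8)-3,5,7,3',4'-penta-O-benzylcatechin (upper unit 2,3-cis-3,4-trans) | O=C(O[C@@H]1[C@@H](c2c(OCc9ccccc9)cc(OCc9ccccc9)c3c2O[C@H](c2ccc(OCc9ccccc9)c(OCc9ccccc9)c2)[C@@H](OCc9ccccc9)C3)c2c(OCc9ccccc9)cc(OCc9ccccc9)c(Br)c2O[C@@H]1c1ccc(OCc9ccccc9)c(OCc9ccccc9)c1)c1cc(OCc9ccccc9)c(OCc9ccccc9)c(OCc9ccccc9)c1 | intermediate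
11 | (E)-1,2-bis(4,4,5,5-tetramethyl-1,3,2-dioxaborolan-2-yl)ethene | CC1(C)OB(/C=C/B2OC(C)(C)C(C)(C)O2)OC1(C)C | starting material
12 | (E)-alkenyl pinacol boronate dimer: the bromo dimer with Br replaced by (E)-2-(4,4,5,5-tetramethyl-1,3,2-dioxaborolan-2-yl)vinyl | O=C(O[C@@H]1[C@@H](c2c(OCc9ccccc9)cc(OCc9ccccc9)c3c2O[C@H](c2ccc(OCc9ccccc9)c(OCc9ccccc9)c2)[C@@H](OCc9ccccc9)C3)c2c(OCc9ccccc9)cc(OCc9ccccc9)c(/C=C/B3OC(C)(C)C(C)(C)O3)c2O[C@@H]1c1ccc(OCc9ccccc9)c(OCc9ccccc9)c1)c1cc(OCc9ccccc9)c(OCc9ccccc9)c(OCc9ccccc9)c1 | intermediate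
13 | potassium (E)-alkenyltrifluoroborate dimer: the bromo dimer with Br replaced by (E)-CH=CH–BF3K | O=C(O[C@@H]1[C@@H](c2c(OCc9ccccc9)cc(OCc9ccccc9)c3c2O[C@H](c2ccc(OCc9ccccc9)c(OCc9ccccc9)c2)[C@@H](OCc9ccccc9)C3)c2c(OCc9ccccc9)cc(OCc9ccccc9)c(/C=C/[B-](F)(F)F)c2O[C@@H]1c1ccc(OCc9ccccc9)c(OCc9ccccc9)c1)c1cc(OCc9ccccc9)c(OCc9ccccc9)c(OCc9ccccc9)c1.[K+] | intermediate
14 | (E)-enol gallate dimer: the bromo dimer with Br replaced by (E)-2-[3,4,5-tris(benzyloxy)benzoyloxy]vinyl | O=C(O[C@@H]1[C@@H](c2c(OCc9ccccc9)cc(OCc9ccccc9)c3c2O[C@H](c2ccc(OCc9ccccc9)c(OCc9ccccc9)c2)[C@@H](OCc9ccccc9)C3)c2c(OCc9ccccc9)cc(OCc9ccccc9)c(/C=C/OC(=O)c3cc(OCc9ccccc9)c(OCc9ccccc9)c(OCc9ccccc9)c3)c2O[C@@H]1c1ccc(OCc9ccccc9)c(OCc9ccccc9)c1)c1cc(OCc9ccccc9)c(OCc9ccccc9)c(OCc9ccccc9)c1 | intermediate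
15 | 3,4-bis(benzyloxy)benzaldehyde | O=Cc1ccc(OCc9ccccc9)c(OCc9ccccc9)c1 | starting material
16 | 3,5-bis(benzyloxy)phenol | Oc1cc(OCc9ccccc9)cc(OCc9ccccc9)c1 | starting material
17 | chloro[3,4-bis(benzyloxy)phenyl]methyl pivalate (racemic) | CC(C)(C)C(=O)OC(Cl)c1ccc(OCc9ccccc9)c(OCc9ccccc9)c1 | intermediate
18 | [3,5-bis(benzyloxy)phenoxy][3,4-bis(benzyloxy)phenyl]methyl pivalate (racemic) | CC(C)(C)C(=O)OC(Oc1cc(OCc9ccccc9)cc(OCc9ccccc9)c1)c1ccc(OCc9ccccc9)c(OCc9ccccc9)c1 | intermediate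
19 | (E)-O-[3,5-bis(benzyloxy)phenyl] oxocarbenium ion of 3,4-bis(benzyloxy)benzaldehyde (paired with the chiral phosphoramide anion) | c1(OCc9ccccc9)cc(OCc9ccccc9)cc(c1)/[O+]=C/c1ccc(OCc9ccccc9)c(OCc9ccccc9)c1 | intermediate
20 | benzylic cation: adduct of the oxocarbenium ion at C3 of the enol gallate, new C2 and C3 both R, cationic C4 attached to C8 of the middle unit | O=C(O[C@@H]1[C@@H](c2c(OCc9ccccc9)cc(OCc9ccccc9)c3c2O[C@H](c2ccc(OCc9ccccc9)c(OCc9ccccc9)c2)[C@@H](OCc9ccccc9)C3)c2c(OCc9ccccc9)cc(OCc9ccccc9)c([CH+][C@@H](OC(=O)c3cc(OCc9ccccc9)c(OCc9ccccc9)c(OCc9ccccc9)c3)[C@H](Oc3cc(OCc9ccccc9)cc(OCc9ccccc9)c3)c3ccc(OCc9ccccc9)c(OCc9ccccc9)c3)c2O[C@@H]1c1ccc(OCc9ccccc9)c(OCc9ccccc9)c1)c1cc(OCc9ccccc9)c(OCc9ccccc9)c(OCc9ccccc9)c1 | intermediate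
21 | nonadeca-O-benzyl trimer: tetra-O-benzyl-3-O-(tri-O-benzylgalloyl)epicatechin-(4β→8)-tetra-O-benzyl-3-O-(tri-O-benzylgalloyl)epicatechin-(4β→8)-penta-O-benzylcatechin, top unit (2R,3R,4R) | O=C(O[C@@H]1[C@@H](c2c(OCc9ccccc9)cc(OCc9ccccc9)c3c2O[C@H](c2ccc(OCc9ccccc9)c(OCc9ccccc9)c2)[C@@H](OCc9ccccc9)C3)c2c(OCc9ccccc9)cc(OCc9ccccc9)c([C@H]3c4c(OCc9ccccc9)cc(OCc9ccccc9)cc4O[C@H](c4ccc(OCc9ccccc9)c(OCc9ccccc9)c4)[C@@H]3OC(=O)c3cc(OCc9ccccc9)c(OCc9ccccc9)c(OCc9ccccc9)c3)c2O[C@@H]1c1ccc(OCc9ccccc9)c(OCc9ccccc9)c1)c1cc(OCc9ccccc9)c(OCc9ccccc9)c(OCc9ccccc9)c1 | intermediate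
22 | epicatechin-3-O-gallate-(4β→8)-epicatechin-3-O-gallate-(4β→8)-catechin (CNP0269915.2) | O=C(O[C@@H]1[C@@H](c2c(O)cc(O)c3c2O[C@H](c2ccc(O)c(O)c2)[C@@H](O)C3)c2c(O)cc(O)c([C@H]3c4c(O)cc(O)cc4O[C@H](c4ccc(O)c(O)c4)[C@@H]3OC(=O)c3cc(O)c(O)c(O)c3)c2O[C@@H]1c1ccc(O)c(O)c1)c1cc(O)c(O)c(O)c1 | target

Step count and risks

Total steps: 13. Longest linear sequence: 10 steps (1, 2, 3, 4, 7, 8, 9, 10, 12, 13).

Steps most likely to fail:

1. Step 12 (proposed new method). What may go wrong: poor facial selectivity of the addition, so that ring C forms with the wrong absolute sense or as the 2,3-trans isomer; and competing Friedel–Crafts capture of the oxocarbenium ion by C6–H positions or by the phloroglucinol ring of the acetal. The fallback uses known flavan-4-yl cation chemistry and sets out from 10. Radical debromination (n-Bu3SnH, AIBN, toluene, 90 °C) should give the C8–H dimer F1. TMSOTf-mediated coupling of F1 with the bromine-capped electrophile 6 (CH2Cl2, −78 °C) should join C8 of the upper unit of F1 to C4 of 6, anti to the 3-O-galloyl group, and give the 8-bromo nonadeca-O-benzyl trimer F2. Hydrogenolysis of F2 (H2, Pd(OH)2/C, Et3N, THF/MeOH/H2O) should remove the benzyl groups and the bromine and return to the route at 22.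

2. Step 10. What may go wrong: protodeboronation of the hindered alkenyl boron species and slow C–O bond formation at copper, or erosion of the (E)-geometry. The fallback sets out from 12. Oxidation of the alkenyl boronate (NaBO3·4H2O, THF/H2O, rt) should give the arylacetaldehyde dimer F3. Acid 5 is converted with (COCl)2 and catalytic DMF into 3,4,5-tris(benzyloxy)benzoyl chloride F4. O-Acylation of the enol of F3 with F4 (Et3N, DMAP, CH2Cl2, 0 °C) should give 14 together with the (Z)-enol gallate dimer F5, which is separated or equilibrated with catalytic iodine. The route is rejoined at 14.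

3. Step 8. What may go wrong: a second coupling at the remaining boron terminus and protodeboronation of the product under the aqueous basic conditions. The fallback sets out from 10 and replaces transmetalation by carbopalladation: a Mizoroki–Heck reaction with pinacol vinylboronate under anhydrous conditions (Pd(OAc)2, P(t-Bu)3·HBF4, n-Bu3N, toluene, 90 °C) should give 12 directly, where the route is rejoined; this fallback makes no new compound (F0).

Further compounds

F1 | step 12 | C8–H dimer: 5,7,3',4'-tetra-O-benzyl-3-O-[3,4,5-tris(benzyloxy)benzoyl]epicatechin-(4β→8)-3,5,7,3',4'-penta-O-benzylcatechin | O=C(O[C@@H]1[C@@H](c2c(OCc9ccccc9)cc(OCc9ccccc9)c3c2O[C@H](c2ccc(OCc9ccccc9)c(OCc9ccccc9)c2)[C@@H](OCc9ccccc9)C3)c2c(OCc9ccccc9)cc(OCc9ccccc9)cc2O[C@@H]1c1ccc(OCc9ccccc9)c(OCc9ccccc9)c1)c1cc(OCc9ccccc9)c(OCc9ccccc9)c(OCc9ccccc9)c1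
F2 | step 12 | 8-bromo nonadeca-O-benzyl trimer: the nonadeca-O-benzyl trimer carrying Br at C8 of the top unit | O=C(O[C@@H]1[C@@H](c2c(OCc9ccccc9)cc(OCc9ccccc9)c3c2O[C@H](c2ccc(OCc9ccccc9)c(OCc9ccccc9)c2)[C@@H](OCc9ccccc9)C3)c2c(OCc9ccccc9)cc(OCc9ccccc9)c([C@H]3c4c(OCc9ccccc9)cc(OCc9ccccc9)c(Br)c4O[C@H](c4ccc(OCc9ccccc9)c(OCc9ccccc9)c4)[C@@H]3OC(=O)c3cc(OCc9ccccc9)c(OCc9ccccc9)c(OCc9ccccc9)c3)c2O[C@@H]1c1ccc(OCc9ccccc9)c(OCc9ccccc9)c1)c1cc(OCc9ccccc9)c(OCc9ccccc9)c(OCc9ccccc9)c1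
F3 | step 10 | arylacetaldehyde dimer: the bromo dimer with Br replaced by CH2CHO | O=C(O[C@@H]1[C@@H](c2c(OCc9ccccc9)cc(OCc9ccccc9)c3c2O[C@H](c2ccc(OCc9ccccc9)c(OCc9ccccc9)c2)[C@@H](OCc9ccccc9)C3)c2c(OCc9ccccc9)cc(OCc9ccccc9)c(CC=O)c2O[C@@H]1c1ccc(OCc9ccccc9)c(OCc9ccccc9)c1)c1cc(OCc9ccccc9)c(OCc9ccccc9)c(OCc9ccccc9)c1
F4 | step 10 | 3,4,5-tris(benzyloxy)benzoyl chloride | ClC(=O)c1cc(OCc9ccccc9)c(OCc9ccccc9)c(OCc9ccccc9)c1
F5 | step 10 | (Z)-enol gallate dimer: the (Z)-isomer of the enol gallate dimer | O=C(O[C@@H]1[C@@H](c2c(OCc9ccccc9)cc(OCc9ccccc9)c3c2O[C@H](c2ccc(OCc9ccccc9)c(OCc9ccccc9)c2)[C@@H](OCc9ccccc9)C3)c2c(OCc9ccccc9)cc(OCc9ccccc9)c(/C=C\OC(=O)c3cc(OCc9ccccc9)c(OCc9ccccc9)c(OCc9ccccc9)c3)c2O[C@@H]1c1ccc(OCc9ccccc9)c(OCc9ccccc9)c1)c1cc(OCc9ccccc9)c(OCc9ccccc9)c(OCc9ccccc9)c1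
F0 | step 8 | none | none
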